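All runs come from a simulation with made-up constants; the scatter is artificial.

A small charge of substrate dropped into much partner is the flask I can solve in my head: substrate meets partner rather than itself, so its target yield is a ceiling. The other extreme is the whole charge poured in at once. Where each recipe stands against these two I reckon below from its substrate per partner.

| flask | substrate | partner | remark | time |
|---|---|---|---|---|
| south-east | 20 mM | 21 mM | run made earlier |  |
| north | 20 mM | 14 mM | run made earlier |  |
| north-west | 20 mM | 32 mM | run made earlier |  |
| north-east | 40 mM | 21 mM | run made earlier |  |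
| epsilon | 20 mM | 21.0 mM (fed, over 10.0 min) | a stirred flask in which partner is dosed at a steady rate over 10.0 min without added volume, worked up at 20 min | 20 min |
| theta | 20 mM | 21.0 mM | everything together in a closed stirred flask, run for 20 min | 20 min |
| beta | 20 mM | 21.0 mM | a single well-mixed tank run continuously and read at steady state, 20 min in it on average |  |
| zeta | 20 mM (fed, over 10.0 min) | 21.0 mM | a stirred flask in which substrate is dosed at a steady rate over 10.0 min without added volume, worked up at 20 min | 20 min |

| run | time / min | target / % | substrate / % |
|---|---|---|---|
| south-east | 3.00 | 11.7 | 6.6 |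
| south-east | 6.00 | 16.5 | 2.2 |
| south-east | 8.00 | 19.3 | 3.7 |
| south-east | 12.0 | 19.7 | 2.1 |
| south-east | 15.0 | 18.3 | 3.2 |
| south-east | 20.0 | 17.2 | 1.2 |
| north | 3.00 | 7.9 | 8.0 |
| north | 6.00 | 11.9 | 2.7 |
| north | 10.0 | 14.0 | 3.4 |
| north | 15.0 | 13.5 | 2.1 |
| north | 20.0 | 15.5 | 2.8 |
| north | 25.0 | 13.6 | 2.4 |
| north-west | 2.00 | 8.7 | 6.1 |
| north-west | 3.00 | 12.6 | 4.3 |
| north-west | 4.00 | 16.1 | 3.0 |
| north-west | 6.00 | 20.3 | 0.9 |
| north-west | 10.0 | 21.7 | 1.0 |
| north-west | 15.0 | 22.9 | 3.8 |
| north-west | 25.0 | 22.8 | 4.3 |
| north-east | 2.00 | 6.8 | 6.6 |
| north-east | 6.00 | 12.0 | 2.4 |
| north-east | 12.0 | 12.6 | 2.8 |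
| north-east | 15.0 | 12.0 | 1.0 |
| north-east | 25.0 | 12.0 | 3.1 |

(standard deviation of a reading: 1 percentage point)

- the stated concentrations are those of everything mixed, before any reaction; amounts are the same in each set-up
- the earlier runs were read with a standard deviation of 1 percentage point
- the feed brings no volume worth counting
- the earlier runs were made in a closed, stirred flask

- the set-up with the highest amount of target at the outlet or at the end, in percent of the substrate put in ("none" if the first two lie within 2 percentage points) (epsilon / theta / beta / zeta / none)
- amount of target at the outlet or at the end, in percent of the substrate put in, epsilon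
- amount of target at the outlet or at the end, in percent of the substrate put in, theta
- amount of target at the outlet or at the end, in percent of the substrate put in, beta
- amount of target at the outlet or at the end, in percent of the substrate put in, zeta

Target levels off at 22.8% in the north-west run, with 0.625 substrate per partner, and at 12.0% in the north-east run, at 1.90. I take target as a ceiling divided by (one plus a factor times that ratio), the form for a path through partner competing with a path of substrate with itself. These two readings give 1.25 for the selectivity factor, the weight of each unit of substrate per partner against target, and a ceiling of 40.7%. For theta, which repeats the south-east run, this gives 18.5%, and that run, unused so far, reads 17.2% at 20.0 min.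

In a dosed flask the ratio that counts is the standing one. The south-east run leaves 6.6% of its substrate at 3.00 min, a loss of 0.906 /min at 21 mM partner. In zeta, at mid-feed, I allow 11.0 mM partner. Feed against loss then gives 4.21 mM substrate, a ratio of 0.383 and 27.5% target. In epsilon I set the whole substrate against the partner dosed by 3.00 min: a ratio of 3.17 and 8.16% target. The tank I leave without a figure, since target in the south-east run still climbs after its substrate has fallen, and a tank's outlet takes material away early. I commit to zeta.

The forecast gives 10% for epsilon, 18.5% for theta, 29% for beta and 28% for zeta, with best none: “Beta and zeta are too close to separate.”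

Best is zeta, at 25.1%, above beta at 19.3%, theta at 18.6% and epsilon at 6.40%. At the end of its feed, 10.0 min, zeta holds 16.2% of its substrate and 39.2% of its partner, a ratio of 0.393; the factor 1.25 turns that into 27.3% target.

    adduct ⇌ target (K = 0.608, k = 0.00269 /s)
    partner → decomposed reagent (k = 5.98 × 10⁻⁵ /s)
    2 substrate → homo dimer (k = 0.695 /M/s)
    substrate + partner ⇌ adduct (K = 1300 /M, k = 0.787 /M/s)

A neighbour flask is zeta with 5.0 mM of substrate. The same reckoning gives a ratio of 0.0339 and 39.0% target; the flask gives 34.3%.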